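**Plan**

- Retrosynthesis: C12–C13 is cut last (sp3–sp2 coupling) into a C12 alkylzinc on a tetranorlabdane core and an enol triflate that already holds C14–C16 and the butenolide. Then C8–OH/C9–H go back to a C8=C9 alkene, and the two ring-B bonds C5–C10 and C6–C7 are cut together.
- Enabling feature: ring B (C5–C6–C7–C8–C9–C10) carries oxygen on C6 and, after the retro-hydration, a C8=C9 double bond. It is therefore the [4+2] adduct of a C5=C6 aryl enol ether and a C7=C8–C9=C10 diene joined through C1–C2–C3 and the quaternary C4. Both partners are electron-rich, so the union is run as a radical-cation cycloaddition at an anode.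
- Forward: geraniol → C4 aldehyde (epoxidation, 1,2-shift) → chain extension to a C9≡C10 alkyne → stereodefined tetrasubstituted diene → (E)-alkenyl iodide → (E)-aryl enol ether → one anodic step closes ring A (C5–C10) and ring B (C6–C7) → hydration of C8=C9 → C12 iodide → coupling with the side chain (butenolide ring made by metathesis) → deprotection.
- Stereochemistry: C4 from Sharpless epoxidation plus a stereospecific siloxymethyl shift; C5, C6, C10 in the key step (relayed from C4, C6 also from the E enol ether); C8/C9 by α-face syn hydroboration; C14/C15 from L-tartaric acid; C16 by CBS reduction.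

Key step: step 14

Remark: locants follow the labdane numbering of the target (C1–C10 decalin, C11–C16 side chain, C17 on C8, C18/C19 on C4, C20 on C10); α is the face opposite to the C10 methyl.

**Core (steps 1–18)**

Step 1
Reactants: 1 geraniol
Product: 2 (2S,3S)-2,3-epoxygeraniol
Conditions: Ti(OiPr)4 (cat.), L-(+)-diethyl tartrate (cat.), t-BuOOH, 4 Å MS, CH2Cl2, −20 °C
Reagents that add atoms: tert-butyl hydroperoxide, CC(C)(C)OO
Why: Sharpless asymmetric epoxidation with the L-(+)-tartrate complex should epoxidise only the allylic 2,3-alkene and give the (2S,3S)-epoxide, which fixes the configuration later carried to C4.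

Step 2
Reactants: 2 (2S,3S)-2,3-epoxygeraniol
Product: 3 (2S,3S)-2,3-epoxygeranyl tert-butyldimethylsilyl ether
Conditions: TBSCl, imidazole, DMF, 0 °C to rt
Reagents that add atoms: tert-butyldimethylsilyl chloride, CC(C)(C)[Si](C)(C)Cl
Why: Standard silylation of the primary alcohol provides the silyl ether needed for the rearrangement.

Step 3
Reactants: 3 (2S,3S)-2,3-epoxygeranyl tert-butyldimethylsilyl ether
Product: 4 (S)-2-[(tert-butyldimethylsilyloxy)methyl]-2,6-dimethylhept-5-enal
Conditions: methylaluminium bis(4-bromo-2,6-di-tert-butylphenoxide), MeAl(OAr)2 (20 mol %), CH2Cl2, −78 to −20 °C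
Reagents that add atoms: none
Why: Lewis-acid epoxide-to-aldehyde (semipinacol-type) rearrangement of an epoxy silyl ether: the epoxide opens at the tertiary carbon and the siloxymethyl group shifts anti to the breaking C–O bond, so the epoxide chirality is transferred to the quaternary C4.

Step 4
Reactants: 4 (S)-2-[(tert-butyldimethylsilyloxy)methyl]-2,6-dimethylhept-5-enal
Product: 5 (S)-1-(tert-butyldimethylsilyloxy)-2-(dimethoxymethyl)-2,6-dimethylhept-5-ene
Conditions: MeOSiMe3 (2.5 equiv), Me3SiOTf (cat.), CH2Cl2, −78 °C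
Reagents that add atoms: methoxytrimethylsilane, CO[Si](C)(C)C
Why: Silyl-triflate-catalysed acetalisation masks the non-enolisable aldehyde without protic acid, so the silyl ether should survive.

Step 5
Reactants: 5 (S)-1-(tert-butyldimethylsilyloxy)-2-(dimethoxymethyl)-2,6-dimethylhept-5-ene
Product: 7 (S)-4-[(tert-butyldimethylsilyloxy)methyl]-5,5-dimethoxy-4-methylpentan-1-ol, via aldehyde 6 (not isolated)
Conditions: O3, CH2Cl2/MeOH, −78 °C; then NaBH4, −78 °C to rt
Reagents that add atoms: ozone, [O-][O+]=O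
Why: Ozonolysis of the only alkene with reductive work-up trims the chain to the C1 alcohol.

Step 6
Reactants: 7 (S)-4-[(tert-butyldimethylsilyloxy)methyl]-5,5-dimethoxy-4-methylpentan-1-ol
Product: 8 (S)-tert-butyl[2-(dimethoxymethyl)-5-iodo-2-methylpentyloxy]dimethylsilane
Conditions: I2, PPh3, imidazole, CH2Cl2, 0 °C
Reagents that add atoms: iodine, II
Why: Appel iodination of the primary alcohol under imidazole buffering should leave acetal and silyl ether intact.

Step 7
Reactants: 8 (S)-tert-butyl[2-(dimethoxymethyl)-5-iodo-2-methylpentyloxy]dimethylsilane; 9 3-butyn-1-ol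
Product: 11 (S)-8-[(tert-butyldimethylsilyloxy)methyl]-9,9-dimethoxy-8-methylnon-3-yn-1-ol, via dilithium salt 10 (not isolated)
Conditions: 9, n-BuLi (2.1 equiv), THF/DMPU, −78 to 0 °C; then 8, 0 °C to rt; H2O
Reagents that add atoms: none
Why: SN2 alkylation of the acetylide carbon of the alkoxide–acetylide dianion forms the C1–C10 bond and places the hydroxyl that directs the next step.

Step 8
Reactants: 11 (S)-8-[(tert-butyldimethylsilyloxy)methyl]-9,9-dimethoxy-8-methylnon-3-yn-1-ol
Product: 13 (3E,8S)-8-[(tert-butyldimethylsilyloxy)methyl]-3-iodo-9,9-dimethoxy-4,8-dimethylnon-3-en-1-ol, via alkenylmagnesium chelate 12 (not isolated)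
Conditions: MeMgBr (4 equiv), Fe(acac)3 (15 mol %), THF, 0 °C; then I2, −78 to 0 °C
Reagents that add atoms: methylmagnesium bromide, C[Mg]Br; iodine, II
Why: Hydroxyl-directed iron-catalysed syn-carbomagnesiation of a homopropargylic alkoxide puts methyl on the distal carbon (C10) and magnesium on C9 in a five-membered chelate, and iodinolysis with retention fixes the alkene geometry (methyl and iodine cis).

Step 9
Reactants: 13 (3E,8S)-8-[(tert-butyldimethylsilyloxy)methyl]-3-iodo-9,9-dimethoxy-4,8-dimethylnon-3-en-1-ol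
Product: 14 (3E,8S)-8-[(tert-butyldimethylsilyloxy)methyl]-9,9-dimethoxy-4,8-dimethyl-3-(prop-1-en-2-yl)non-3-en-1-ol
Conditions: isopropenyl-B(pin), Pd(dppf)Cl2 (5 mol %), K3PO4, THF/H2O, 60 °C
Reagents that add atoms: 2-isopropenyl-4,4,5,5-tetramethyl-1,3,2-dioxaborolane, CC(=C)B1OC(C)(C)C(C)(C)O1
Why: Suzuki–Miyaura coupling with retention gives the diene in which the C10 methyl is cis and the tether trans to the isopropenyl group.

Step 10
Reactants: 14 (3E,8S)-8-[(tert-butyldimethylsilyloxy)methyl]-9,9-dimethoxy-4,8-dimethyl-3-(prop-1-en-2-yl)non-3-en-1-ol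
Product: 15 (2S,6E)-1-(tert-butyldimethylsilyloxy)-9-chloro-2-(dimethoxymethyl)-2,6-dimethyl-7-(prop-1-en-2-yl)non-6-ene
Conditions: PPh3, N-chlorosuccinimide, THF, 0 °C to rt
Reagents that add atoms: N-chlorosuccinimide, ClN1C(=O)CCC1=O
Why: Appel-type chlorination turns the C12 hydroxyl into a chloride that is inert through the next seven steps and is a poor enough leaving group not to be displaced by the later C8 hydroxyl.

Step 11
Reactants: 15 (2S,6E)-1-(tert-butyldimethylsilyloxy)-9-chloro-2-(dimethoxymethyl)-2,6-dimethyl-7-(prop-1-en-2-yl)non-6-ene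
Product: 16 (2S,6E)-2-[(tert-butyldimethylsilyloxy)methyl]-9-chloro-2,6-dimethyl-7-(prop-1-en-2-yl)non-6-enal
Conditions: Et3SiOTf, 2,4,6-collidine, CH2Cl2, 0 °C; then H2O
Reagents that add atoms: water, O
Why: Buffered silyl-triflate/collidine acetal cleavage through a collidinium intermediate should free the aldehyde without touching the silyl ether or isomerising the diene.

Step 12
Reactants: 16 (2S,6E)-2-[(tert-butyldimethylsilyloxy)methyl]-9-chloro-2,6-dimethyl-7-(prop-1-en-2-yl)non-6-enal
Product: 17 tert-butyl{[(2R,3E)-2-[(4E)-7-chloro-4-methyl-5-(prop-1-en-2-yl)hept-4-en-1-yl]-4-iodo-2-methylbut-3-en-1-yl]oxy}dimethylsilane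
Conditions: CrCl2 (6 equiv), CHI3 (2 equiv), dioxane/THF (6:1), rt
Reagents that add atoms: iodoform, IC(I)I
Why: Takai iodoolefination: the geminal dichromium species made from iodoform and divalent chromium adds to the non-enolisable aldehyde and eliminates to the (E)-alkenyl iodide, while the primary chloride, the silyl ether and the diene are inert to CrCl2.

Step 13
Reactants: 17 tert-butyl{[(2R,3E)-2-[(4E)-7-chloro-4-methyl-5-(prop-1-en-2-yl)hept-4-en-1-yl]-4-iodo-2-methylbut-3-en-1-yl]oxy}dimethylsilane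
Product: 18 tert-butyl{[(2R,3E)-2-[(4E)-7-chloro-4-methyl-5-(prop-1-en-2-yl)hept-4-en-1-yl]-4-(4-methoxyphenoxy)-2-methylbut-3-en-1-yl]oxy}dimethylsilane
Conditions: 4-MeOC6H4OH (1.5 equiv), CuI (10 mol %), N,N-dimethylglycine hydrochloride (30 mol %), Cs2CO3 (2 equiv), dioxane, 60 °C
Reagents that add atoms: 4-methoxyphenol, COc1ccc(O)cc1
Why: Copper-catalysed Ullmann-type C–O coupling of an alkenyl iodide with a phenol proceeds with retention of alkene geometry and so gives the C5=C6 aryl enol ether as the single (E)-isomer, and the primary chloride should not be displaced by caesium aryloxide in dioxane at this temperature.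

Step 14
Reactants: 18 (3E)-aryl enol ether triene
Product: 19 12-chloro-6α-(4-methoxyphenoxy)-18-(tert-butyldimethylsilyloxy)-13,14,15,16-tetranorlabd-8-ene (5α-H, 10β-CH3, 4β-CH3)
Conditions: constant-current electrolysis (about 0.3 F/mol), carbon-felt anode, Pt cathode, undivided cell, LiClO4 (1.0 M) in MeNO2, rt
Reagents that add atoms: none
Why: Proposed new method: one-electron oxidation of the p-methoxyphenyl enol ether (the most easily oxidised π-system) at the anode gives a radical cation whose C5 is attacked by C10 of the tethered tetraalkyl diene, the distonic intermediate (C6 cation stabilised by the aryloxy group, allyl radical over C7–C8–C9) closes C6–C7, and the cyclohexene radical cation is reduced by the anisyl group and then by fresh substrate, so that a catalytic amount of charge suffices. The closest known reaction types are the radical-cation Diels–Alder reaction of aryl enol ethers and anethole-type alkenes with simple dienes under anodic, photoredox or aminium-salt initiation, which is intermolecular or uses styrene dienophiles, and the intramolecular anodic coupling of enol ethers with tethered alkenes, which ends in solvent capture; neither has been shown for a tethered enol ether–diene pair that must form a quaternary ring-fusion carbon. Ring A closes by 6-exo attack of C10 on C5 through a chair and ring B by 6-endo closure of the allyl terminus C7 on C6 (a concerted [4+2] event gives the same adduct, and a [2+2] adduct at C6–C9 would be a vinylcyclobutane expected to rearrange to it under the same conditions). C10 and C5: chair with the dienyl residue equatorial and the C10 methyl axial, hence H-5 trans to that methyl, the absolute sense being relayed from C4 (CH2OTBS equatorial, methyl axial); C6: the E geometry of 18 places the aryloxy group trans to C4, that is equatorial (α), in a concerted or fast stepwise closure, and the same site is preferred if C5–C6 rotates in the intermediate because the axial site is syn-axial to the C4 and C10 methyls. The step needs cycloaddition rather than hydrolysis or oligomerisation (dry LiClO4/MeNO2, low charge), trans fusion, and facial selectivity with respect to C4, which rests only on the size difference between CH3 and CH2OTBS and is the weakest point.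

Step 15
Reactants: 19 12-chloro-6α-(4-methoxyphenoxy)-18-(tert-butyldimethylsilyloxy)-13,14,15,16-tetranorlabd-8-ene
Product: 21 12-chloro-6α-(4-methoxyphenoxy)-18-(tert-butyldimethylsilyloxy)-13,14,15,16-tetranorlabdan-8α-ol (9α-H), via 8α-alkylborane 20 (not isolated)
Conditions: BH3·THF (3 equiv), THF, 0 to 40 °C; then NaBO3·4H2O, THF/H2O, rt
Reagents that add atoms: sodium perborate, [Na+].[Na+].O[B-]1(O)OO[B-](O)(O)OO1
Why: Hydroboration–oxidation: syn addition from the α face (β face blocked by the C10 methyl) with boron on the less hindered C8 should give the 8α-OH/8β-CH3 and 9α-H centres at once, and the mild perborate work-up avoids alkoxide attack on the C12 chloride.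

Step 16
Reactants: 21 12-chloro-6α-(4-methoxyphenoxy)-18-(tert-butyldimethylsilyloxy)-13,14,15,16-tetranorlabdan-8α-ol
Product: 22 12-chloro-18-(tert-butyldimethylsilyloxy)-13,14,15,16-tetranorlabdane-6α,8α-diol
Conditions: (NH4)2Ce(NO3)6, MeCN/H2O (4:1), 0 °C
Reagents that add atoms: none
Why: Oxidative dearylation of the p-methoxyphenyl ether by tetravalent cerium frees the C6 hydroxyl with the C6–O bond, and hence the configuration, untouched.

Step 17
Reactants: 22 12-chloro-18-(tert-butyldimethylsilyloxy)-13,14,15,16-tetranorlabdane-6α,8α-diol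
Product: 23 12-chloro-18-(tert-butyldimethylsilyloxy)-6α,8α-bis(triethylsilyloxy)-13,14,15,16-tetranorlabdane
Conditions: Et3SiOTf, 2,6-lutidine, CH2Cl2, −78 to 0 °C
Reagents that add atoms: triethylsilyl trifluoromethanesulfonate, CC[Si](CC)(CC)OS(=O)(=O)C(F)(F)F
Why: Silylation of both hydroxyls removes acidic protons before the organozinc is made and keeps the C8 oxygen from closing a tetrahydrofuran onto C12.

Step 18
Reactants: 23 12-chloro-18-(tert-butyldimethylsilyloxy)-6α,8α-bis(triethylsilyloxy)-13,14,15,16-tetranorlabdane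
Product: 24 12-iodo-18-(tert-butyldimethylsilyloxy)-6α,8α-bis(triethylsilyloxy)-13,14,15,16-tetranorlabdane
Conditions: NaI, NaHCO3, 2-butanone, 80 °C
Reagents that add atoms: sodium iodide, [Na+].[I-]
Why: Finkelstein exchange at the unhindered primary carbon gives the iodide needed for zinc insertion.

**Side-chain fragment (steps 19–25)**

Step 19
Reactants: 25 dimethyl (4R,5R)-2,2-dimethyl-1,3-dioxolane-4,5-dicarboxylate
Product: 26 (4R,5R)-N,N'-dimethoxy-N,N',2,2-tetramethyl-1,3-dioxolane-4,5-dicarboxamide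
Conditions: MeNH(OMe)·HCl, i-PrMgCl, THF, −20 °C
Reagents that add atoms: N,O-dimethylhydroxylamine hydrochloride, CNOC.Cl
Why: Aminolysis of both esters by the magnesium amide gives the bis-Weinreb amide; the two stereocentres (later C14 and C15) come unchanged from L-tartaric acid.

Step 20
Reactants: 26 (4R,5R)-N,N'-dimethoxy-N,N',2,2-tetramethyl-1,3-dioxolane-4,5-dicarboxamide
Product: 27 (4R,5R)-5-acetyl-N-methoxy-N,2,2-trimethyl-1,3-dioxolane-4-carboxamide
Conditions: MeMgBr (1.1 equiv), THF, −78 to −20 °C; aq. NH4Cl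
Reagents that add atoms: methylmagnesium bromide, C[Mg]Br
Why: Mono-addition of a Grignard reagent to the C2-symmetric bis-Weinreb amide should stop after one amide because the first chelated tetrahedral intermediate deactivates the molecule toward a second addition.

Step 21
Reactants: 27 (4R,5R)-5-acetyl-N-methoxy-N,2,2-trimethyl-1,3-dioxolane-4-carboxamide
Product: 28 1-{(4R,5R)-5-[methoxy(methyl)carbamoyl]-2,2-dimethyl-1,3-dioxolan-4-yl}ethenyl trifluoromethanesulfonate
Conditions: KN(SiMe3)2, PhNTf2, THF, −78 °C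
Reagents that add atoms: N-phenylbis(trifluoromethanesulfonimide), O=S(=O)(N(c1ccccc1)S(=O)(=O)C(F)(F)F)C(F)(F)F
Why: Kinetic enolisation on the methyl side and O-triflation give the 1,1-disubstituted enol triflate that becomes C13 and its methylene.

Step 22
Reactants: 28 1-{(4R,5R)-5-[methoxy(methyl)carbamoyl]-2,2-dimethyl-1,3-dioxolan-4-yl}ethenyl trifluoromethanesulfonate
Product: 29 1-{(4R,5R)-2,2-dimethyl-5-(2-methylprop-2-enoyl)-1,3-dioxolan-4-yl}ethenyl trifluoromethanesulfonate
Conditions: CH2=C(CH3)MgBr, THF, −78 to 0 °C; aq. NH4Cl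
Reagents that add atoms: isopropenylmagnesium bromide, CC(=C)[Mg]Br
Why: Grignard addition to the remaining Weinreb amide gives the isopropenyl ketone (C16 carbonyl); the enol triflate is inert without a catalyst.

Step 23
Reactants: 29 1-{(4R,5R)-2,2-dimethyl-5-(2-methylprop-2-enoyl)-1,3-dioxolan-4-yl}ethenyl trifluoromethanesulfonate
Product: 30 1-{(4R,5S)-5-[(1R)-1-hydroxy-2-methylprop-2-en-1-yl]-2,2-dimethyl-1,3-dioxolan-4-yl}ethenyl trifluoromethanesulfonate
Conditions: (R)-2-methyl-CBS-oxazaborolidine (20 mol %), BH3·SMe2, THF, −40 °C; MeOH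
Reagents that add atoms: none
Why: Corey–Bakshi–Shibata 1,2-reduction under catalyst control (isopropenyl taken as the large group) should give the (R)-carbinol at C16, which is also the Felkin–Anh sense of the α-alkoxy ketone.

Step 24
Reactants: 30 1-{(4R,5S)-5-[(1R)-1-hydroxy-2-methylprop-2-en-1-yl]-2,2-dimethyl-1,3-dioxolan-4-yl}ethenyl trifluoromethanesulfonate
Product: 31 acrylate ester of 30 at the C16 hydroxyl
Conditions: acryloyl chloride, i-Pr2NEt, CH2Cl2, −78 to 0 °C
Reagents that add atoms: acryloyl chloride, C=CC(=O)Cl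
Why: O-acylation of the secondary alcohol sets up the diene for ring closure.

Step 25
Reactants: 31 acrylate ester of 30
Product: 32 1-{(4R,5S)-2,2-dimethyl-5-[(2R)-3-methyl-5-oxo-2,5-dihydrofuran-2-yl]-1,3-dioxolan-4-yl}ethenyl trifluoromethanesulfonate
Conditions: second-generation Grubbs catalyst, (H2IMes)(PCy3)Cl2Ru=CHPh (10 mol %), CH2Cl2, 40 °C
Reagents that add atoms: none
Why: Ring-closing metathesis of the acrylate with the isopropenyl group forms the 4-methylbutenolide; the electron-poor enol triflate alkene should not take part.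

**Union and deprotection (steps 26–27)**

Step 26
Reactants: 24 12-iodo-18-(tert-butyldimethylsilyloxy)-6α,8α-bis(triethylsilyloxy)-13,14,15,16-tetranorlabdane; 32 butenolide enol triflate
Product: 34 fully protected target (18-O-TBS; 6,8-di-O-TES; 14,15-O-isopropylidene), via alkylzinc iodide 33 (not isolated)
Conditions: Zn dust (activated with Me3SiCl), LiCl, THF, 40 °C; then 32, Pd(PPh3)4 (5 mol %), THF/NMP, rt to 50 °C
Reagents that add atoms: none
Why: Negishi sp3–sp2 coupling of a primary alkylzinc iodide with an alkenyl triflate forms C12–C13 under neutral conditions that the base-sensitive butenolide should tolerate, and it touches no stereocentre.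

Step 27
Reactants: 34 fully protected target
Product: 35 target, (5R)-5-{(1R,2S)-1,2-dihydroxy-3-methylidene-5-[(1R,2R,4S,4aR,5R,8aS)-2,4-dihydroxy-5-(hydroxymethyl)-2,5,8a-trimethyldecahydronaphthalen-1-yl]pentyl}-4-methylfuran-2(5H)-one
Conditions: CF3CO2H/H2O/THF (1:1:3), 0 °C to rt
Reagents that add atoms: none
Why: Mild aqueous acid hydrolysis should remove the three silyl ethers and the acetonide in one operation without base, which the butenolide C16–H would not tolerate.

**Compound list**

1 | geraniol | CC(C)=CCC/C(C)=C/CO | starting material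
2 | (2S,3S)-2,3-epoxygeraniol | CC(C)=CCC[C@]1(C)O[C@H]1CO | intermediate
3 | (2S,3S)-2,3-epoxygeranyl tert-butyldimethylsilyl ether | CC(C)=CCC[C@]1(C)O[C@H]1CO[Si](C)(C)C(C)(C)C | intermediate
4 | (S)-2-[(tert-butyldimethylsilyloxy)methyl]-2,6-dimethylhept-5-enal | CC(C)=CCC[C@@](C)(CO[Si](C)(C)C(C)(C)C)C=O | intermediate
5 | (S)-1-(tert-butyldimethylsilyloxy)-2-(dimethoxymethyl)-2,6-dimethylhept-5-ene | CC(C)=CCC[C@@](C)(CO[Si](C)(C)C(C)(C)C)C(OC)OC | intermediate
6 | (S)-4-[(tert-butyldimethylsilyloxy)methyl]-5,5-dimethoxy-4-methylpentanal | O=CCC[C@@](C)(CO[Si](C)(C)C(C)(C)C)C(OC)OC | intermediate (not isolated)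
7 | (S)-4-[(tert-butyldimethylsilyloxy)methyl]-5,5-dimethoxy-4-methylpentan-1-ol | OCCC[C@@](C)(CO[Si](C)(C)C(C)(C)C)C(OC)OC | intermediate
8 | (S)-tert-butyl[2-(dimethoxymethyl)-5-iodo-2-methylpentyloxy]dimethylsilane | ICCC[C@@](C)(CO[Si](C)(C)C(C)(C)C)C(OC)OC | intermediate
9 | 3-butyn-1-ol | C#CCCO | starting material
10 | dilithium salt of 3-butyn-1-ol (lithium 4-lithiobut-3-yn-1-olate) | [Li]C#CCCO[Li] | intermediate (not isolated)
11 | (S)-8-[(tert-butyldimethylsilyloxy)methyl]-9,9-dimethoxy-8-methylnon-3-yn-1-ol | OCCC#CCCC[C@@](C)(CO[Si](C)(C)C(C)(C)C)C(OC)OC | intermediate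
12 | alkenylmagnesium bromide alkoxide chelate (Mg on C9, cis to the new C10 methyl) | Br[Mg]OCC/C([Mg]Br)=C(/C)CCC[C@@](C)(CO[Si](C)(C)C(C)(C)C)C(OC)OC | intermediate (not isolated)
13 | (3E,8S)-8-[(tert-butyldimethylsilyloxy)methyl]-3-iodo-9,9-dimethoxy-4,8-dimethylnon-3-en-1-ol | OCC/C(I)=C(/C)CCC[C@@](C)(CO[Si](C)(C)C(C)(C)C)C(OC)OC | intermediate
14 | (3E,8S)-8-[(tert-butyldimethylsilyloxy)methyl]-9,9-dimethoxy-4,8-dimethyl-3-(prop-1-en-2-yl)non-3-en-1-ol | OCC/C(C(C)=C)=C(/C)CCC[C@@](C)(CO[Si](C)(C)C(C)(C)C)C(OC)OC | intermediate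
15 | (2S,6E)-1-(tert-butyldimethylsilyloxy)-9-chloro-2-(dimethoxymethyl)-2,6-dimethyl-7-(prop-1-en-2-yl)non-6-ene | ClCC/C(C(C)=C)=C(/C)CCC[C@@](C)(CO[Si](C)(C)C(C)(C)C)C(OC)OC | intermediate
16 | (2S,6E)-2-[(tert-butyldimethylsilyloxy)methyl]-9-chloro-2,6-dimethyl-7-(prop-1-en-2-yl)non-6-enal | ClCC/C(C(C)=C)=C(/C)CCC[C@@](C)(CO[Si](C)(C)C(C)(C)C)C=O | intermediate
17 | tert-butyl{[(2R,3E)-2-[(4E)-7-chloro-4-methyl-5-(prop-1-en-2-yl)hept-4-en-1-yl]-4-iodo-2-methylbut-3-en-1-yl]oxy}dimethylsilane | ClCC/C(C(C)=C)=C(/C)CCC[C@@](C)(CO[Si](C)(C)C(C)(C)C)/C=C/I | intermediate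
18 | tert-butyl{[(2R,3E)-2-[(4E)-7-chloro-4-methyl-5-(prop-1-en-2-yl)hept-4-en-1-yl]-4-(4-methoxyphenoxy)-2-methylbut-3-en-1-yl]oxy}dimethylsilane | ClCC/C(C(C)=C)=C(/C)CCC[C@@](C)(CO[Si](C)(C)C(C)(C)C)/C=C/Oc1ccc(OC)cc1 | intermediate
19 | 12-chloro-6α-(4-methoxyphenoxy)-18-(tert-butyldimethylsilyloxy)-13,14,15,16-tetranorlabd-8-ene | ClCCC=1[C@@]2(C)CCC[C@@](C)(CO[Si](C)(C)C(C)(C)C)[C@@H]2[C@@H](Oc3ccc(OC)cc3)CC=1C | intermediate
20 | 8α-boryl (BH2) 9α-H alkylborane from 19 | ClCC[C@@H]1[C@@]2(C)CCC[C@@](C)(CO[Si](C)(C)C(C)(C)C)[C@@H]2[C@@H](Oc3ccc(OC)cc3)C[C@@]1(C)B | intermediate (not isolated)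
21 | 12-chloro-6α-(4-methoxyphenoxy)-18-(tert-butyldimethylsilyloxy)-13,14,15,16-tetranorlabdan-8α-ol | ClCC[C@@H]1[C@@]2(C)CCC[C@@](C)(CO[Si](C)(C)C(C)(C)C)[C@@H]2[C@@H](Oc3ccc(OC)cc3)C[C@@]1(C)O | intermediate
22 | 12-chloro-18-(tert-butyldimethylsilyloxy)-13,14,15,16-tetranorlabdane-6α,8α-diol | ClCC[C@@H]1[C@@]2(C)CCC[C@@](C)(CO[Si](C)(C)C(C)(C)C)[C@@H]2[C@@H](O)C[C@@]1(C)O | intermediate
23 | 12-chloro-18-(tert-butyldimethylsilyloxy)-6α,8α-bis(triethylsilyloxy)-13,14,15,16-tetranorlabdane | ClCC[C@@H]1[C@@]2(C)CCC[C@@](C)(CO[Si](C)(C)C(C)(C)C)[C@@H]2[C@@H](O[Si](CC)(CC)CC)C[C@@]1(C)O[Si](CC)(CC)CC | intermediate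
24 | 12-iodo-18-(tert-butyldimethylsilyloxy)-6α,8α-bis(triethylsilyloxy)-13,14,15,16-tetranorlabdane | ICC[C@@H]1[C@@]2(C)CCC[C@@](C)(CO[Si](C)(C)C(C)(C)C)[C@@H]2[C@@H](O[Si](CC)(CC)CC)C[C@@]1(C)O[Si](CC)(CC)CC | intermediate
25 | dimethyl (4R,5R)-2,2-dimethyl-1,3-dioxolane-4,5-dicarboxylate (from L-tartaric acid) | COC(=O)[C@@H]1OC(C)(C)O[C@H]1C(=O)OC | starting material
26 | (4R,5R)-N,N'-dimethoxy-N,N',2,2-tetramethyl-1,3-dioxolane-4,5-dicarboxamide | CON(C)C(=O)[C@@H]1OC(C)(C)O[C@H]1C(=O)N(C)OC | intermediate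
27 | (4R,5R)-5-acetyl-N-methoxy-N,2,2-trimethyl-1,3-dioxolane-4-carboxamide | CC(=O)[C@@H]1OC(C)(C)O[C@H]1C(=O)N(C)OC | intermediate
28 | 1-{(4R,5R)-5-[methoxy(methyl)carbamoyl]-2,2-dimethyl-1,3-dioxolan-4-yl}ethenyl trifluoromethanesulfonate | C=C(OS(=O)(=O)C(F)(F)F)[C@@H]1OC(C)(C)O[C@H]1C(=O)N(C)OC | intermediate
29 | 1-{(4R,5R)-2,2-dimethyl-5-(2-methylprop-2-enoyl)-1,3-dioxolan-4-yl}ethenyl trifluoromethanesulfonate | C=C(OS(=O)(=O)C(F)(F)F)[C@@H]1OC(C)(C)O[C@H]1C(=O)C(C)=C | intermediate
30 | 1-{(4R,5S)-5-[(1R)-1-hydroxy-2-methylprop-2-en-1-yl]-2,2-dimethyl-1,3-dioxolan-4-yl}ethenyl trifluoromethanesulfonate | C=C(OS(=O)(=O)C(F)(F)F)[C@@H]1OC(C)(C)O[C@H]1[C@H](O)C(C)=C | intermediate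
31 | acrylate ester of 30 | C=C(OS(=O)(=O)C(F)(F)F)[C@@H]1OC(C)(C)O[C@H]1[C@H](OC(=O)C=C)C(C)=C | intermediate
32 | 1-{(4R,5S)-2,2-dimethyl-5-[(2R)-3-methyl-5-oxo-2,5-dihydrofuran-2-yl]-1,3-dioxolan-4-yl}ethenyl trifluoromethanesulfonate | C=C(OS(=O)(=O)C(F)(F)F)[C@@H]1OC(C)(C)O[C@H]1[C@@H]2OC(=O)C=C2C | intermediate
33 | C12 alkylzinc iodide from 24 | I[Zn]CC[C@@H]1[C@@]2(C)CCC[C@@](C)(CO[Si](C)(C)C(C)(C)C)[C@@H]2[C@@H](O[Si](CC)(CC)CC)C[C@@]1(C)O[Si](CC)(CC)CC | intermediate (not isolated)
34 | fully protected target (18-O-TBS; 6,8-di-O-TES; 14,15-O-isopropylidene) | C=C(CC[C@@H]1[C@@]2(C)CCC[C@@](C)(CO[Si](C)(C)C(C)(C)C)[C@@H]2[C@@H](O[Si](CC)(CC)CC)C[C@@]1(C)O[Si](CC)(CC)CC)[C@@H]3OC(C)(C)O[C@H]3[C@@H]4OC(=O)C=C4C | intermediate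
35 | target CNP0301623.1 | C=C(CC[C@@H]1[C@@]2(C)CCC[C@@](C)(CO)[C@@H]2[C@@H](O)C[C@@]1(C)O)[C@H](O)[C@@H](O)[C@@H]1OC(=O)C=C1C | target

**Step count and risks**

Total steps: 27. Longest linear sequence: 20 (steps 1–18, 26, 27); the side-chain fragment takes 7 steps (19–25).

Steps most likely to fail:

1. Step 14. The radical cation may be diverted before ring closure (enol ether hydrolysis, oligomerisation, a [2+2] closure that does not rearrange), or the cyclisation may show poor facial selectivity with respect to C4 or give cis fusion. Fallback with known chemistry, setting out from aldehyde 16: borylative Takai–Utimoto olefination (CrCl2, LiI, Cl2CHB(pin), THF) should give the (E)-alkenylboronate F1. Heating (toluene, BHT, 160 °C, sealed tube) brings about the thermal intramolecular Diels–Alder reaction of the alkenylboronate to the 6α-boryl octalin F2, the E geometry placing boron trans to C4. Hydroboration of the C8=C9 bond with BH3·THF as in step 15, followed by NaBO3 oxidation of both C–B bonds with retention, comes back to the route at diol 22.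

2. Step 15. Borane may add slowly to the hindered tetrasubstituted C8=C9 bond or place boron on C9. Fallback, setting out from 19: epoxidation with dimethyldioxirane (acetone, 0 °C) from the α face gives the 8α,9α-epoxide F3. Reductive opening with Cp2TiCl (made from Cp2TiCl2 and Zn; trivalent titanium) and 1,4-cyclohexadiene in THF should cleave the C9–O bond, leave the oxygen on C8 and deliver hydrogen to the C9 radical from the α face, coming back at 21.

3. Step 26. Zinc insertion may be incomplete, coupling with the α-branched enol triflate may be slow, or the butenolide may be lost (ring opening or C16 epimerisation) during the coupling. Fallback, setting out from 24 and 31: alkylzinc 33 is coupled under the same palladium catalysis with acrylate 31, which holds no lactone yet, to give the coupled acrylate F4. Ring-closing metathesis with the second-generation Grubbs catalyst then builds the butenolide after the union and comes back at 34.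

Further compounds
F1 | step 14 | (E)-alkenylboronate from 16 (pinacol ester, boron on C6) | ClCC/C(C(C)=C)=C(/C)CCC[C@@](C)(CO[Si](C)(C)C(C)(C)C)/C=C/B1OC(C)(C)C(C)(C)O1
F2 | step 14 | 12-chloro-6α-(pinacolatoboryl)-18-(tert-butyldimethylsilyloxy)-13,14,15,16-tetranorlabd-8-ene | ClCCC=1[C@@]2(C)CCC[C@@](C)(CO[Si](C)(C)C(C)(C)C)[C@@H]2[C@@H](B3OC(C)(C)C(C)(C)O3)CC=1C
F3 | step 15 | 8α,9α-epoxide of 19 | ClCC[C@]13[C@@]2(C)CCC[C@@](C)(CO[Si](C)(C)C(C)(C)C)[C@@H]2[C@@H](Oc4ccc(OC)cc4)C[C@@]1(C)O3
F4 | step 26 | coupled acrylate (core joined to C13; C16 acrylate and isopropenyl not yet ring-closed) | C=C(CC[C@@H]1[C@@]2(C)CCC[C@@](C)(CO[Si](C)(C)C(C)(C)C)[C@@H]2[C@@H](O[Si](CC)(CC)CC)C[C@@]1(C)O[Si](CC)(CC)CC)[C@@H]3OC(C)(C)O[C@H]3[C@H](OC(=O)C=C)C(C)=C
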